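**Retrosynthetic overview**
1. Target 29 ⇐ tris-TBS ether 28 by global desilylation. The only ring, the dihydropyranone, is closed in the last-but-one step by ring-closing metathesis of the acrylate/vinyl diester 27.
2. Key disconnection: the C5–O ester bond of 27 ⇒ dienoic acid 25 + homopropargylic acrylate 16, joined by a new rhodium-catalysed addition of the acid across the alkyne, which also sets C5.
3. 16 ⇐ aldehyde 12 (catalytic asymmetric propargylation sets C6, then acryloylation) ⇐ Negishi sp3–sp2 coupling of iodide 4 (from lipase-desymmetrised meso-2,4-dimethylpentane-1,5-diol) with vinyl bromide 8 (from (S)-but-3-yn-2-ol).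
4. 25 ⇐ enal 23 (Horner–Wadsworth–Emmons) ⇐ cross-metathesis of 21 with methacrolein ⇐ (S)-4-vinylbutyrolactone 19 from asymmetric rhodium conjugate addition to furan-2(5H)-one.
5. Ring order: one ring only (pyranone numbering O1, C2(=O), C3=C4, C5, C6), formed after all stereocentres are in place.

TBS = tert-butyldimethylsilyl throughout.

Assumption: Amano lipase AK acetylates the meso diol 2 to (2R,4S)-5-acetoxy-2,4-dimethylpentan-1-ol (= 3), the sense I recall as commonly reported; if a batch gave the antipode, lipase hydrolysis of the diacetate would supply 3.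

Step 1
Reactants: 1 meso-2,4-dimethylglutaric anhydride
Product: 2 meso-(2R,4S)-2,4-dimethylpentane-1,5-diol
Conditions: LiAlH4, THF, 0 °C to reflux; Fieser work-up
Reagents that add atoms: none
Why: Hydride reduction of the cyclic anhydride gives the diol without touching the two methyl-bearing carbons, so the product stays meso.

Step 2
Reactants: 2 meso-(2R,4S)-2,4-dimethylpentane-1,5-diol
Product: 3 (2S,4R)-5-hydroxy-2,4-dimethylpentyl acetate
Conditions: Amano lipase AK, vinyl acetate, THF, 23 °C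
Reagents that add atoms: vinyl acetate, CC(=O)OC=C
Why: Enzymatic desymmetrisation (lipase transesterification) acylates one enantiotopic CH2OH, which fixes both methyl stereocentres (the future C4′ R and C6′ S) in high ee.

Step 3
Reactants: 3 (2S,4R)-5-hydroxy-2,4-dimethylpentyl acetate
Product: 4 (2S,4R)-5-iodo-2,4-dimethylpentyl acetate
Conditions: I2, PPh3, imidazole, CH2Cl2, 0 °C
Reagents that add atoms: iodine, II
Why: Appel-type iodination displaces the activated primary oxygen at CH2 and leaves the acetate and both stereocentres untouched.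

Step 4
Reactants: 5 (S)-but-3-yn-2-ol
Product: 6 tert-butyl{[(2S)-but-3-yn-2-yl]oxy}dimethylsilane
Conditions: TBSCl, imidazole, DMF, 23 °C
Reagents that add atoms: tert-butyldimethylsilyl chloride, CC(C)(C)[Si](C)(C)Cl
Why: Standard O-silylation; the carbinol stereocentre (the future (S)-allylic alcohol) comes from the chiral pool.

Step 5
Reactants: 6 tert-butyl{[(2S)-but-3-yn-2-yl]oxy}dimethylsilane
Product: 8 {[(2S)-3-bromobut-3-en-2-yl]oxy}(tert-butyl)dimethylsilane, via (Z)-2-bromoalkenyl-9-BBN adduct 7 (not isolated)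
Conditions: B-bromo-9-BBN, CH2Cl2, 0 °C; then AcOH, 0 to 23 °C; aq. NaHCO3
Reagents that add atoms: B-bromo-9-borabicyclo[3.3.1]nonane, BrB1C2CCCC1CCC2
Why: syn-Bromoboration of the terminal alkyne puts bromine on the internal carbon, and protodeboronation with acetic acid then gives the 2-bromoalkene (haloboration–protonolysis).

Step 6
Reactants: 4 (2S,4R)-5-iodo-2,4-dimethylpentyl acetate; 8 {[(2S)-3-bromobut-3-en-2-yl]oxy}(tert-butyl)dimethylsilane
Product: 10 (2S,4R,7S)-7-(TBSO)-2,4-dimethyl-6-methylideneoctyl acetate, via alkylzinc iodide 9 (not isolated)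
Conditions: Zn dust (BrCH2CH2Br/TMSCl-activated), LiCl, THF, 40 °C; then 8, PdCl2(dppf) (3 mol %), THF, 25–40 °C
Reagents that add atoms: none
Why: Knochel zinc insertion followed by Negishi sp3–sp2 cross-coupling (oxidative addition of zerovalent palladium into the C–Br bond, transmetalation, reductive elimination) forms C3′–C2′; no stereocentre is at a reacting carbon.

Step 7
Reactants: 10 (2S,4R,7S)-7-(TBSO)-2,4-dimethyl-6-methylideneoctyl acetate
Product: 11 (2S,4R,7S)-7-(TBSO)-2,4-dimethyl-6-methylideneoctan-1-ol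
Conditions: K2CO3 (cat.), MeOH, 23 °C
Reagents that add atoms: none
Why: Base-catalysed transesterification removes the acetate; the silyl ether and alkene are inert.

Step 8
Reactants: 11 (2S,4R,7S)-7-(TBSO)-2,4-dimethyl-6-methylideneoctan-1-ol
Product: 12 (2S,4R,7S)-7-(TBSO)-2,4-dimethyl-6-methylideneoctanal
Conditions: TEMPO (10 mol %), PhI(OAc)2, CH2Cl2, 23 °C
Reagents that add atoms: none
Why: Oxoammonium (TEMPO/PhI(OAc)2) oxidation stops at the aldehyde under non-basic conditions, so the α-methyl stereocentre is not epimerised; 12 is used at once.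

Step 9
Reactants: 12 (2S,4R,7S)-7-(TBSO)-2,4-dimethyl-6-methylideneoctanal; 13 allenylboronic acid pinacol ester
Product: 14 (4S,5S,7R,10S)-10-(TBSO)-5,7-dimethyl-9-methylideneundec-1-yn-4-ol
Conditions: (S)-TRIP phosphoric acid (5 mol %), 4 Å MS, toluene, 0 °C; aq. NaHCO3
Reagents that add atoms: none
Why: Chiral phosphoric acid-catalysed allenylboration (SE2′ propargylation through a closed chair transition state) delivers the propargyl group to the Si face and sets C6 as the 4S alcohol; this is also the Felkin–Anh face, so catalyst and substrate reinforce (the (S)-acid is chosen by analogy with the reported sense of allylboration and should be confirmed, e.g. by Mosher analysis).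

Step 10
Reactants: 14 (4S,5S,7R,10S)-10-(TBSO)-5,7-dimethyl-9-methylideneundec-1-yn-4-ol; 15 acryloyl chloride
Product: 16 (4S,5S,7R,10S)-10-(TBSO)-5,7-dimethyl-9-methylideneundec-1-yn-4-yl prop-2-enoate
Conditions: iPr2NEt, DMAP (cat.), CH2Cl2, −20 to 0 °C
Reagents that add atoms: none
Why: O-Acylation of the secondary alcohol; the acrylate masks O6 and brings in C2–C3 of the lactone.

Step 11
Reactants: 17 furan-2(5H)-one; 18 potassium vinyltrifluoroborate
Product: 19 (4S)-4-ethenyloxolan-2-one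
Conditions: [Rh(cod)2]PF6 (3 mol %), (S)-BINAP (3.3 mol %), toluene/H2O 20:1, 105 °C
Reagents that add atoms: none
Why: Hayashi–Miyaura asymmetric conjugate addition: the vinyl rhodium–(S)-BINAP complex adds to one enantioface of the butenolide and sets the (S) centre, by analogy with the known sense for cyclic enones.

Step 12
Reactants: 19 (4S)-4-ethenyloxolan-2-one
Product: 20 (2S)-2-ethenylbutane-1,4-diol
Conditions: LiAlH4, THF, 0 °C; Fieser work-up
Reagents that add atoms: none
Why: Hydride reduction of the lactone gives the 1,4-diol; the stereocentre is not involved.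

Step 13
Reactants: 20 (2S)-2-ethenylbutane-1,4-diol
Product: 21 (2S)-1,4-bis(TBSO)-2-ethenylbutane
Conditions: TBSCl (2.4 equiv), imidazole, DMF, 23 °C
Reagents that add atoms: tert-butyldimethylsilyl chloride, CC(C)(C)[Si](C)(C)Cl
Why: Double O-silylation gives protection that survives the later steps and falls off in the final fluoride step.

Step 14
Reactants: 21 (2S)-1,4-bis(TBSO)-2-ethenylbutane; 22 methacrolein
Product: 23 (2E,4S)-6-(TBSO)-4-[(TBSO)methyl]-2-methylhex-2-enal
Conditions: second-generation Hoveyda–Grubbs catalyst RuCl2(=CH-C6H4-2-OiPr)(H2IMes) (5 mol %), methacrolein (5 equiv), CH2Cl2, 40 °C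
Reagents that add atoms: none
Why: Olefin cross-metathesis of the terminal alkene with methacrolein gives the trisubstituted enal, with E geometry set by thermodynamic control.

Step 15
Reactants: 23 (2E,4S)-6-(TBSO)-4-[(TBSO)methyl]-2-methylhex-2-enal; 24 (diethoxyphosphoryl)acetic acid
Product: 25 (2E,4E,6S)-8-(TBSO)-6-[(TBSO)methyl]-4-methylocta-2,4-dienoic acid
Conditions: 24 (1.5 equiv), nBuLi (3.0 equiv), THF, −78 °C; then 23, −78 to 23 °C; cold 1 M HCl work-up
Reagents that add atoms: none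
Why: Horner–Wadsworth–Emmons olefination with the dianion of the phosphonoacetic acid gives the (2E)-acid directly and saves an ester hydrolysis.

Step 16
Reactants: 16 (4S,5S,7R,10S)-10-(TBSO)-5,7-dimethyl-9-methylideneundec-1-yn-4-yl prop-2-enoate; 25 (2E,4E,6S)-8-(TBSO)-6-[(TBSO)methyl]-4-methylocta-2,4-dienoic acid
Product: 27 (3R,4R,5S,7R,10S)-4-(acryloyloxy)-10-(TBSO)-5,7-dimethyl-9-methylideneundec-1-en-3-yl (2E,4E,6S)-8-(TBSO)-6-[(TBSO)methyl]-4-methylocta-2,4-dienoate, via allenyl acrylate 26 (not isolated)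
Conditions: [Rh(cod)Cl]2 (3 mol %), Cp-DIOP (7 mol %, whichever enantiomer gives 27), 16 (1.2 equiv), ClCH2CH2Cl, 70 °C
Reagents that add atoms: none
Why: Proposed new method: monovalent rhodium adds the O–H of 25 to give a trivalent rhodium hydride carboxylate, which hydrometalates the alkyne, β-hydride-eliminates to allene 26, re-adds to a π-allyl rhodium carboxylate and reductively eliminates the C–O bond at the branched terminus, the DIOP-type ligand choosing the allyl face so that the new ester carbon is 3R (syn to the acrylate-bearing carbon); the closest known reaction type is the rhodium-catalysed redox-neutral coupling of terminal alkynes or allenes with carboxylic acids to branched allylic esters, which to my knowledge has not been shown on a β-acyloxy alkyne to build a syn-1,2-diol diester under catalyst control.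

Step 17
Reactants: 27 (3R,4R,5S,7R,10S)-4-(acryloyloxy)-10-(TBSO)-5,7-dimethyl-9-methylideneundec-1-en-3-yl (2E,4E,6S)-8-(TBSO)-6-[(TBSO)methyl]-4-methylocta-2,4-dienoate
Product: 28 (2R,3R)-2-[(2S,4R,7S)-7-(TBSO)-4-methyl-6-methylideneoctan-2-yl]-6-oxo-3,6-dihydro-2H-pyran-3-yl (2E,4E,6S)-8-(TBSO)-6-[(TBSO)methyl]-4-methylocta-2,4-dienoate
Conditions: second-generation Grubbs catalyst RuCl2(=CHPh)(PCy3)(H2IMes) (5 mol %), CH2Cl2 (2 mM), 40 °C
Reagents that add atoms: none
Why: Ring-closing metathesis of the acrylate with the monosubstituted vinyl group closes the six-membered unsaturated lactone far faster than the 1,1-disubstituted or conjugated trisubstituted alkenes can react; the cis (5R,6R) relationship is already set.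

Step 18
Reactants: 28 (2R,3R)-2-[(2S,4R,7S)-7-(TBSO)-4-methyl-6-methylideneoctan-2-yl]-6-oxo-3,6-dihydro-2H-pyran-3-yl (2E,4E,6S)-8-(TBSO)-6-[(TBSO)methyl]-4-methylocta-2,4-dienoate
Product: 29 (2R,3R)-2-[(2S,4R,7S)-7-hydroxy-4-methyl-6-methylideneoctan-2-yl]-6-oxo-3,6-dihydro-2H-pyran-3-yl (2E,4E,6S)-8-hydroxy-6-(hydroxymethyl)-4-methylocta-2,4-dienoate
Conditions: HF·pyridine, pyridine, THF, 0 to 23 °C
Reagents that add atoms: none
Why: Fluoride-driven desilylation under buffered, non-basic conditions removes all three TBS groups and leaves the base-sensitive 5-acyloxy lactone and the dienoate intact.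

**Compound list**
1 | meso-2,4-dimethylglutaric anhydride, (3R,5S)-3,5-dimethyloxane-2,6-dione | C[C@@H]1C[C@H](C)C(=O)OC1=O | starting material
2 | meso-(2R,4S)-2,4-dimethylpentane-1,5-diol | OC[C@H](C)C[C@H](C)CO | intermediate
3 | (2S,4R)-5-hydroxy-2,4-dimethylpentyl acetate | OC[C@H](C)C[C@H](C)COC(C)=O | intermediate
4 | (2S,4R)-5-iodo-2,4-dimethylpentyl acetate | IC[C@H](C)C[C@H](C)COC(C)=O | intermediate
5 | (S)-but-3-yn-2-ol | C#C[C@H](C)O | starting material
6 | tert-butyl{[(2S)-but-3-yn-2-yl]oxy}dimethylsilane | C#C[C@H](C)O[Si](C)(C)C(C)(C)C | intermediate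
7 | 9-[(1Z,3S)-2-bromo-3-(TBSO)but-1-en-1-yl]-9-borabicyclo[3.3.1]nonane | Br/C(=C\B1C2CCCC1CCC2)[C@H](C)O[Si](C)(C)C(C)(C)C | intermediate
8 | {[(2S)-3-bromobut-3-en-2-yl]oxy}(tert-butyl)dimethylsilane | C=C(Br)[C@H](C)O[Si](C)(C)C(C)(C)C | intermediate
9 | [(2R,4S)-5-acetoxy-2,4-dimethylpentyl]zinc iodide | I[Zn]C[C@H](C)C[C@H](C)COC(C)=O | intermediate
10 | (2S,4R,7S)-7-(TBSO)-2,4-dimethyl-6-methylideneoctyl acetate | C=C(C[C@H](C)C[C@H](C)COC(C)=O)[C@H](C)O[Si](C)(C)C(C)(C)C | intermediate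
11 | (2S,4R,7S)-7-(TBSO)-2,4-dimethyl-6-methylideneoctan-1-ol | C=C(C[C@H](C)C[C@H](C)CO)[C@H](C)O[Si](C)(C)C(C)(C)C | intermediate
12 | (2S,4R,7S)-7-(TBSO)-2,4-dimethyl-6-methylideneoctanal | C=C(C[C@H](C)C[C@H](C)C=O)[C@H](C)O[Si](C)(C)C(C)(C)C | intermediate
13 | allenylboronic acid pinacol ester | C=C=CB1OC(C)(C)C(C)(C)O1 | starting material
14 | (4S,5S,7R,10S)-10-(TBSO)-5,7-dimethyl-9-methylideneundec-1-yn-4-ol | C=C(C[C@H](C)C[C@H](C)[C@@H](O)CC#C)[C@H](C)O[Si](C)(C)C(C)(C)C | intermediate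
15 | acryloyl chloride | C=CC(=O)Cl | starting material
16 | (4S,5S,7R,10S)-10-(TBSO)-5,7-dimethyl-9-methylideneundec-1-yn-4-yl prop-2-enoate | C=C(C[C@H](C)C[C@H](C)[C@@H](OC(=O)C=C)CC#C)[C@H](C)O[Si](C)(C)C(C)(C)C | intermediate
17 | furan-2(5H)-one | O=C1OCC=C1 | starting material
18 | potassium vinyltrifluoroborate | [K+].C=C[B-](F)(F)F | starting material
19 | (4S)-4-ethenyloxolan-2-one | C=C[C@H]1COC(=O)C1 | intermediate
20 | (2S)-2-ethenylbutane-1,4-diol | C=C[C@@H](CO)CCO | intermediate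
21 | (2S)-1,4-bis(TBSO)-2-ethenylbutane | C=C[C@@H](CO[Si](C)(C)C(C)(C)C)CCO[Si](C)(C)C(C)(C)C | intermediate
22 | methacrolein (2-methylprop-2-enal) | C=C(C)C=O | starting material
23 | (2E,4S)-6-(TBSO)-4-[(TBSO)methyl]-2-methylhex-2-enal | O=C/C(C)=C/[C@@H](CO[Si](C)(C)C(C)(C)C)CCO[Si](C)(C)C(C)(C)C | intermediate
24 | (diethoxyphosphoryl)acetic acid | CCOP(=O)(CC(=O)O)OCC | starting material
25 | (2E,4E,6S)-8-(TBSO)-6-[(TBSO)methyl]-4-methylocta-2,4-dienoic acid | OC(=O)/C=C/C(C)=C/[C@@H](CO[Si](C)(C)C(C)(C)C)CCO[Si](C)(C)C(C)(C)C | intermediate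
26 | (4R,5S,7R,10S)-10-(TBSO)-5,7-dimethyl-9-methylideneundeca-1,2-dien-4-yl prop-2-enoate | C=C(C[C@H](C)C[C@H](C)[C@@H](OC(=O)C=C)C=C=C)[C@H](C)O[Si](C)(C)C(C)(C)C | intermediate
27 | (3R,4R,5S,7R,10S)-4-(acryloyloxy)-10-(TBSO)-5,7-dimethyl-9-methylideneundec-1-en-3-yl (2E,4E,6S)-8-(TBSO)-6-[(TBSO)methyl]-4-methylocta-2,4-dienoate | C=C(C[C@H](C)C[C@H](C)[C@@H](OC(=O)C=C)[C@@H](C=C)OC(=O)/C=C/C(C)=C/[C@@H](CO[Si](C)(C)C(C)(C)C)CCO[Si](C)(C)C(C)(C)C)[C@H](C)O[Si](C)(C)C(C)(C)C | intermediate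
28 | (2R,3R)-2-[(2S,4R,7S)-7-(TBSO)-4-methyl-6-methylideneoctan-2-yl]-6-oxo-3,6-dihydro-2H-pyran-3-yl (2E,4E,6S)-8-(TBSO)-6-[(TBSO)methyl]-4-methylocta-2,4-dienoate | C=C(C[C@H](C)C[C@H](C)[C@H]1OC(=O)C=C[C@H]1OC(=O)/C=C/C(C)=C/[C@@H](CO[Si](C)(C)C(C)(C)C)CCO[Si](C)(C)C(C)(C)C)[C@H](C)O[Si](C)(C)C(C)(C)C | intermediate
29 | (2R,3R)-2-[(2S,4R,7S)-7-hydroxy-4-methyl-6-methylideneoctan-2-yl]-6-oxo-3,6-dihydro-2H-pyran-3-yl (2E,4E,6S)-8-hydroxy-6-(hydroxymethyl)-4-methylocta-2,4-dienoate | C=C(C[C@H](C)C[C@H](C)[C@H]1OC(=O)C=C[C@H]1OC(=O)/C=C/C(C)=C/[C@@H](CO)CCO)[C@H](C)O | target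

**Step count**
Total: 18 steps. Longest linear sequence: 11 steps (1, 2, 3, 6, 7, 8, 9, 10, 16, 17, 18).

**Three steps most likely to fail**

Step 16 (the proposed new coupling). Risks: β-acyloxy elimination from the σ-allyl rhodium species to a diene, linear instead of branched ester, or poor catalyst control of the syn/anti ratio. Fallback with known chemistry, setting out from aldehyde 12 and returning at 28: Brown syn-alkoxyallylboration with (Z)-γ-(methoxymethoxy)allyl-diisopinocampheylborane (from allyl methoxymethyl ether, sBuLi, (−)-Ipc2BOMe and BF3·OEt2, −78 °C, then NaOH/H2O2; Si-face attack, Felkin-matched) gives (3R,4R,5S,7R,10S)-10-(TBSO)-3-(methoxymethoxy)-5,7-dimethyl-9-methylideneundec-1-en-4-ol F1. Acryloyl chloride 15 with iPr2NEt gives (3R,4R,5S,7R,10S)-10-(TBSO)-3-(methoxymethoxy)-5,7-dimethyl-9-methylideneundec-1-en-4-yl prop-2-enoate F2. Ring-closing metathesis with the second-generation Grubbs catalyst gives (5R,6R)-6-[(2S,4R,7S)-7-(TBSO)-4-methyl-6-methylideneoctan-2-yl]-5-(methoxymethoxy)-5,6-dihydro-2H-pyran-2-one F3. Me2BBr in CH2Cl2 at −78 °C removes the methoxymethyl group to give (5R,6R)-6-[(2S,4R,7S)-7-(TBSO)-4-methyl-6-methylideneoctan-2-yl]-5-hydroxy-5,6-dihydro-2H-pyran-2-one F4. Yamaguchi esterification of F4 with acid 25 (2,4,6-trichlorobenzoyl chloride, Et3N, DMAP, toluene) gives 28. This path also closes the ring before the dienoate is present, so it covers a failure of step 17 as well.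

Step 11 (asymmetric vinyl addition to the sluggish butenolide acceptor). Risks: low conversion, protodeboronation, moderate ee. Fallback setting out from 17 and returning at 19: copper-mediated conjugate addition of vinylmagnesium bromide (CuBr·SMe2, TMSCl, THF, −78 °C) gives racemic 4-ethenyloxolan-2-one F5. Ring opening with (S)-1-phenylethylamine gives diastereomeric hydroxy amides, from which (3S)-3-(hydroxymethyl)-N-[(1S)-1-phenylethyl]pent-4-enamide F6 is separated by crystallisation or chromatography. Heating F6 in dilute H2SO4/dioxane relactonises it to 19 (classical resolution instead of asymmetric catalysis).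

Step 14 (cross-metathesis to a trisubstituted enal next to a branched allylic carbon). Risks: low conversion, homodimer of 21. Fallback setting out from 21 and returning at 23: ozonolysis (O3, CH2Cl2, −78 °C, then PPh3) gives (2R)-4-(TBSO)-2-[(TBSO)methyl]butanal F7, and Wittig olefination of F7 with 2-(triphenylphosphoranylidene)propanal (toluene, 80 °C) gives the (E)-enal 23.

**Further compounds**
F1 | step 16 | (3R,4R,5S,7R,10S)-10-(TBSO)-3-(methoxymethoxy)-5,7-dimethyl-9-methylideneundec-1-en-4-ol | C=C(C[C@H](C)C[C@H](C)[C@@H](O)[C@@H](C=C)OCOC)[C@H](C)O[Si](C)(C)C(C)(C)C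
F2 | step 16 | (3R,4R,5S,7R,10S)-10-(TBSO)-3-(methoxymethoxy)-5,7-dimethyl-9-methylideneundec-1-en-4-yl prop-2-enoate | C=C(C[C@H](C)C[C@H](C)[C@@H](OC(=O)C=C)[C@@H](C=C)OCOC)[C@H](C)O[Si](C)(C)C(C)(C)C
F3 | step 16 | (5R,6R)-6-[(2S,4R,7S)-7-(TBSO)-4-methyl-6-methylideneoctan-2-yl]-5-(methoxymethoxy)-5,6-dihydro-2H-pyran-2-one | C=C(C[C@H](C)C[C@H](C)[C@H]1OC(=O)C=C[C@H]1OCOC)[C@H](C)O[Si](C)(C)C(C)(C)C
F4 | step 16 | (5R,6R)-6-[(2S,4R,7S)-7-(TBSO)-4-methyl-6-methylideneoctan-2-yl]-5-hydroxy-5,6-dihydro-2H-pyran-2-one | C=C(C[C@H](C)C[C@H](C)[C@H]1OC(=O)C=C[C@H]1O)[C@H](C)O[Si](C)(C)C(C)(C)C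
F5 | step 11 | racemic 4-ethenyloxolan-2-one | C=CC1COC(=O)C1
F6 | step 11 | (3S)-3-(hydroxymethyl)-N-[(1S)-1-phenylethyl]pent-4-enamide | C=C[C@@H](CO)CC(=O)N[C@@H](C)c1ccccc1
F7 | step 14 | (2R)-4-(TBSO)-2-[(TBSO)methyl]butanal | O=C[C@@H](CO[Si](C)(C)C(C)(C)C)CCO[Si](C)(C)C(C)(C)C
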